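The retrosynthesis first cuts the two end alkenes C7=C8 and C7'=C8' (twofold Julia–Kocienski olefination), leaving crocetin dialdehyde and two copies of one C10 ring sulfone.
In the ring unit (carotenoid numbering: C1 = CMe2, C2 and C3 = CH2, C5 = ring carbon bearing methyl, C6 = ring CH stereocentre, C7 = first chain carbon) the C6–C7 bond is cut next.
C6 is wedged between the quaternary C1 and C5 but lies 1,3 to C4 across C5, so C7 is handed over from an oxygen on C4 by a [2,3] shift that also parks the alkene at C4=C5, the ε-ring position.
The C4 carbinol goes back to 2,4,4-trimethylcyclohex-2-enone, whose only ring is cut at C1–C2 and C5=C6 (Robinson annulation of isobutyraldehyde and pent-1-en-3-one).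
Forward order: ring, C4–OH, O–CH2Sn, C6–C7, sulfone, then both ring units are joined to the C20 chain in one flask.
Stereochemistry: CBS reduction sets C4 (S), the suprafacial shift transfers it to C6 (R), and nothing later touches C6. The inner chain alkenes arrive as E in the dialdehyde, and the olefination sets C7=C8 and C7'=C8'.

Key step: step 4

Assumption: all-E crocetin dialdehyde is taken as a purchasable C20 building block, and the polyene steps are run under argon with exclusion of light.

Step 1
Reactants: 1 isobutyraldehyde; 2 pent-1-en-3-one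
Product: 5 2,4,4-trimethylcyclohex-2-en-1-one, via keto aldehyde 3 (not isolated), via aldol 4 (not isolated)
Conditions: H2SO4 (cat.), toluene, 45–50 °C, then reflux, Dean–Stark
Reagents that add atoms: none
Why: Acid-catalysed Robinson annulation, in which Michael addition of the aldehyde enol (a single α-hydrogen, so one mode only) to the enone forms C1–C2 of keto aldehyde 3, and intramolecular aldol condensation of the ketone CH2 onto the aldehyde closes the six-membered ring at C5–C6 and dehydrates aldol 4 to the conjugated enone, leaving no stereocentre.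

Step 2
Reactants: 5 2,4,4-trimethylcyclohex-2-en-1-one
Product: 6 (1S)-2,4,4-trimethylcyclohex-2-en-1-ol
Conditions: (R)-2-methyl-CBS-oxazaborolidine (10 mol%), BH3·SMe2, THF, −20 °C; then MeOH
Reagents that add atoms: none
Why: Corey–Bakshi–Shibata 1,2-reduction, in which the ketone binds the catalyst boron anti to the larger 2-methylalkenyl arm and the nitrogen-bound borane delivers hydride to one face through a six-membered transition state, which with the (R)-catalyst should give the S carbinol at C4 (the sense is to be confirmed by Mosher ester analysis before material is carried on).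

Step 3
Reactants: 6 (1S)-2,4,4-trimethylcyclohex-2-en-1-ol; 7 tributyl(iodomethyl)stannane
Product: 9 tributyl{[(1S)-2,4,4-trimethylcyclohex-2-en-1-yl]oxymethyl}stannane, via potassium alkoxide 8 (not isolated)
Conditions: KH, THF, 0 °C; then 7, 0 °C to rt
Reagents that add atoms: none
Why: Williamson etherification in which the potassium alkoxide displaces iodide from the unhindered, tin-activated CH2I carbon by SN2, and because the C4–O bond is never broken the S configuration is kept.

Step 4
Reactants: 9 tributyl{[(1S)-2,4,4-trimethylcyclohex-2-en-1-yl]oxymethyl}stannane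
Product: 12 [(1R)-2,6,6-trimethylcyclohex-2-en-1-yl]methanol ((R)-α-cyclogeraniol), via lithiomethyl ether 10 (not isolated), via lithium alkoxide 11 (not isolated)
Conditions: n-BuLi, THF, −78 °C; then H2O
Reagents that add atoms: none
Why: Tin–lithium exchange gives the unstabilised α-alkoxymethyllithium 10, whose carbanion carbon bonds to C6 while C4–O breaks and the alkene moves to C4=C5 in a concerted suprafacial [2,3]-sigmatropic shift through a five-membered envelope transition state, leaving lithium alkoxide 11. The closest known reaction type is the Still–Wittig rearrangement of cyclohexenyl stannylmethyl ethers, used to place hydroxymethyl groups beside quaternary carbons. No ring is closed; one C–C bond and one stereocentre are formed. The new C6 centre is controlled by the C4 carbinol, since the tethered carbon can only reach the ring face that carries the oxygen, so 4S becomes 6R (1,3-chirality transfer). The step needs the [2,3] shift to outrun the [1,2] shift and protonation of the carbanion, and this should be secured by the lack of anion stabilisation, the low temperature and the pseudoaxial preference of the C4 oxygen (A(1,2) strain with the C5 methyl), which holds CH2Li over C6 on the face opposite to the pseudoaxial C1 methyl. The alkene can only end at C4=C5, so the unconjugated ring isomer is fixed by mechanism and never by an acid or base equilibrium.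

Step 5
Reactants: 12 (R)-α-cyclogeraniol
Product: 13 1-phenyl-5-({[(1R)-2,6,6-trimethylcyclohex-2-en-1-yl]methyl}sulfanyl)-1H-tetrazole
Conditions: 1-phenyl-1H-tetrazole-5-thiol, PPh3, DIAD, THF, 0 °C to rt
Reagents that add atoms: 1-phenyl-1H-tetrazole-5-thiol, Sc1nnnn1-c1ccccc1
Why: Mitsunobu thioetherification in which the acidic tetrazolethiol protonates the betaine and its thiolate displaces the oxyphosphonium at primary C7 by SN2 under neutral conditions, so that neither C6 nor the C4=C5 alkene is touched.

Step 6
Reactants: 13 1-phenyl-5-({[(1R)-2,6,6-trimethylcyclohex-2-en-1-yl]methyl}sulfanyl)-1H-tetrazole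
Product: 14 1-phenyl-5-({[(1R)-2,6,6-trimethylcyclohex-2-en-1-yl]methyl}sulfonyl)-1H-tetrazole
Conditions: (NH4)6Mo7O24·4H2O (cat.), 30% aq. H2O2, EtOH, 0 °C to rt
Reagents that add atoms: hydrogen peroxide, OO
Why: Molybdate-catalysed peroxide oxidation of the sulfide through the sulfoxide to the sulfone, chosen over a peracid because the peroxomolybdate attacks sulfur readily but is slow to epoxidise an unactivated trisubstituted alkene.

Step 7
Reactants: 14 1-phenyl-5-({[(1R)-2,6,6-trimethylcyclohex-2-en-1-yl]methyl}sulfonyl)-1H-tetrazole (2 equivalents); 15 crocetin dialdehyde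
Product: 18 (6R,6'R)-ε,ε-carotene, via potassium sulfonyl carbanion 16 (not isolated), via apo-aldehyde 17 (not isolated)
Conditions: KN(SiMe3)2, THF, −78 °C; then 15, −78 to −20 °C, dark; then H2O
Reagents that add atoms: none
Why: Twofold Julia–Kocienski olefination in which the C7 sulfonyl carbanion 16 adds to each aldehyde of the C2-symmetric dial (first giving apo-aldehyde 17), and the β-alkoxide undergoes Smiles transfer of the tetrazole with loss of SO2 and the tetrazolone, which with a branched non-conjugated sulfone and a potassium counter-ion should favour E at C7=C8 and C7'=C8', while C6, being β to the sulfone, is not deprotonated at −78 °C and should keep its configuration.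

Compound list
1 | isobutyraldehyde (2-methylpropanal) | CC(C)C=O | starting material
2 | pent-1-en-3-one | CCC(=O)C=C | starting material
3 | 2,2-dimethyl-5-oxoheptanal (keto aldehyde, not isolated) | CCC(=O)CCC(C)(C)C=O | intermediate
4 | 3-hydroxy-2,4,4-trimethylcyclohexan-1-one (aldol, racemic diastereomer mixture, not isolated) | CC1C(O)C(C)(C)CCC1=O | intermediate
5 | 2,4,4-trimethylcyclohex-2-en-1-one | CC1=CC(C)(C)CCC1=O | intermediate
6 | (1S)-2,4,4-trimethylcyclohex-2-en-1-ol | CC1=CC(C)(C)CC[C@@H]1O | intermediate
7 | tributyl(iodomethyl)stannane | CCCC[Sn](CI)(CCCC)CCCC | starting material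
8 | potassium (1S)-2,4,4-trimethylcyclohex-2-en-1-olate (not isolated) | CC1=CC(C)(C)CC[C@@H]1[O-].[K+] | intermediate
9 | tributyl{[(1S)-2,4,4-trimethylcyclohex-2-en-1-yl]oxymethyl}stannane | CC1=CC(C)(C)CC[C@@H]1OC[Sn](CCCC)(CCCC)CCCC | intermediate
10 | {[(1S)-2,4,4-trimethylcyclohex-2-en-1-yl]oxy}methyllithium (not isolated) | CC1=CC(C)(C)CC[C@@H]1OC[Li] | intermediate
11 | lithium [(1R)-2,6,6-trimethylcyclohex-2-en-1-yl]methanolate (not isolated) | CC1=CCCC(C)(C)[C@H]1C[O-].[Li+] | intermediate
12 | [(1R)-2,6,6-trimethylcyclohex-2-en-1-yl]methanol, (R)-α-cyclogeraniol | CC1=CCCC(C)(C)[C@H]1CO | intermediate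
13 | 1-phenyl-5-({[(1R)-2,6,6-trimethylcyclohex-2-en-1-yl]methyl}sulfanyl)-1H-tetrazole | CC1=CCCC(C)(C)[C@H]1CSc1nnnn1-c1ccccc1 | intermediate
14 | 1-phenyl-5-({[(1R)-2,6,6-trimethylcyclohex-2-en-1-yl]methyl}sulfonyl)-1H-tetrazole | CC1=CCCC(C)(C)[C@H]1CS(=O)(=O)c1nnnn1-c1ccccc1 | intermediate
15 | crocetin dialdehyde (all-E-2,6,11,15-tetramethylhexadeca-2,4,6,8,10,12,14-heptaenedial) | O=C/C(C)=C/C=C/C(C)=C/C=C/C=C(C)/C=C/C=C(C)/C=O | starting material
16 | potassium salt of sulfone 14, carbanion at C7 (not isolated) | CC1=CCCC(C)(C)[C@H]1[CH-]S(=O)(=O)c1nnnn1-c1ccccc1.[K+] | intermediate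
17 | (6R)-8'-apo-ε-caroten-8'-al (mono-olefination product, not isolated) | CC1=CCCC(C)(C)[C@H]1/C=C/C(C)=C/C=C/C(C)=C/C=C/C=C(C)/C=C/C=C(C)/C=O | intermediate
18 | (6R,6'R)-ε,ε-carotene | CC1=CCCC(C)(C)[C@H]1/C=C/C(C)=C/C=C/C(C)=C/C=C/C=C(C)/C=C/C=C(C)/C=C/[C@H]1C(C)=CCCC1(C)C | target

Total step count: 7. Longest linear sequence: 7 steps (from 1 and 2 to 18).

Steps most likely to fail

Step 4. The oxymethyl carbanion may undergo the [1,2] shift or be protonated before it reaches the crowded C6, so that carbon is delivered to C4 or not at all. The fallback keeps the same syn 1,3-transfer from the C4 oxygen but uses a directed cuprate substitution, setting out from 6 and returning at 12. Alcohol 6 with PhNCO and Et3N in CH2Cl2 should give (1S)-2,4,4-trimethylcyclohex-2-en-1-yl N-phenylcarbamate F1. Deprotonation of its N–H (n-BuLi, THF, −78 °C), addition of CuI and then (i-PrO)Me2SiCH2MgCl should deliver the silylmethyl group to C6 from the carbamate-bearing face by syn-SN2' substitution, giving {[(1R)-2,6,6-trimethylcyclohex-2-en-1-yl]methyl}(isopropoxy)dimethylsilane F2. Tamao oxidation of the C–Si bond (H2O2, KF, KHCO3, THF/MeOH) then gives 12.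

Step 7. The hindered branched carbanion may stop after the first olefination, give poor E/Z control at C7=C8, or the excess base may move the ring alkene into conjugation. Minor Z isomers alone would be handled by thermal equilibration in heptane and crystallisation. If the coupling itself fails, the chain is built outward from the ring in the classical C15 + C10 + C15 manner, setting out from 12 and returning at 18.
- Buffered Dess–Martin oxidation (NaHCO3, CH2Cl2, 0 °C) of 12 should give (1R)-2,6,6-trimethylcyclohex-2-ene-1-carbaldehyde F3, used at once because C6 is now epimerisable.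
- Base-free Wittig reaction of F3 with 1-(triphenylphosphoranylidene)propan-2-one in toluene should give (R)-α-ionone F4 and set C7=C8 as E.
- Addition of vinylmagnesium bromide (THF, −20 °C) should give vinyl-α-ionol F5 as a mixture of C9 epimers.
- PPh3·HBr in MeOH should convert F5 with allylic transposition into the C15 salt triphenyl{(2E,4E)-3-methyl-5-[(1R)-2,6,6-trimethylcyclohex-2-en-1-yl]penta-2,4-dien-1-yl}phosphonium bromide F6.
- Twofold Wittig reaction of F6 with commercial (2E,4E,6E)-2,7-dimethylocta-2,4,6-trienedial (O=C/C(C)=C/C=C/C=C(C)/C=O; NaOMe, MeOH/CH2Cl2), followed by thermal equilibration to the all-E isomer, should give 18.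

Step 2. Hydride delivery may be poorly face-selective because methyl is a small α-substituent, or the borane may hydroborate the alkene. The fallback separates reduction from enantiodiscrimination, setting out from 5 and returning at 6. Luche reduction (NaBH4, CeCl3·7H2O, MeOH, 0 °C) should give racemic 2,4,4-trimethylcyclohex-2-en-1-ol F7. Lipase-catalysed acylation (immobilised Candida antarctica lipase B, vinyl acetate, MTBE, rt) should esterify the R enantiomer faster, giving (1R)-2,4,4-trimethylcyclohex-2-en-1-yl acetate F8. Unreacted (S)-alcohol 6 is recovered by chromatography after slightly more than half conversion.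

Further compounds
F1 | step 4 | (1S)-2,4,4-trimethylcyclohex-2-en-1-yl N-phenylcarbamate | CC1=CC(C)(C)CC[C@@H]1OC(=O)Nc1ccccc1
F2 | step 4 | {[(1R)-2,6,6-trimethylcyclohex-2-en-1-yl]methyl}(isopropoxy)dimethylsilane | CC1=CCCC(C)(C)[C@H]1C[Si](C)(C)OC(C)C
F3 | step 7 | (1R)-2,6,6-trimethylcyclohex-2-ene-1-carbaldehyde, (R)-α-cyclocitral | CC1=CCCC(C)(C)[C@H]1C=O
F4 | step 7 | (3E)-4-[(1R)-2,6,6-trimethylcyclohex-2-en-1-yl]but-3-en-2-one, (R)-α-ionone | CC1=CCCC(C)(C)[C@H]1/C=C/C(C)=O
F5 | step 7 | (1E)-3-methyl-1-[(1R)-2,6,6-trimethylcyclohex-2-en-1-yl]penta-1,4-dien-3-ol, vinyl-α-ionol (C3 epimer mixture) | CC1=CCCC(C)(C)[C@H]1/C=C/C(C)(O)C=C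
F6 | step 7 | triphenyl{(2E,4E)-3-methyl-5-[(1R)-2,6,6-trimethylcyclohex-2-en-1-yl]penta-2,4-dien-1-yl}phosphonium bromide | CC1=CCCC(C)(C)[C@H]1/C=C/C(C)=C/C[P+](c1ccccc1)(c1ccccc1)c1ccccc1.[Br-]
F7 | step 2 | racemic 2,4,4-trimethylcyclohex-2-en-1-ol | CC1=CC(C)(C)CCC1O
F8 | step 2 | (1R)-2,4,4-trimethylcyclohex-2-en-1-yl acetate | CC1=CC(C)(C)CC[C@H]1OC(C)=O
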